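Assumption: the target is achiral (no stereocentre, and rotation about the diaryl ether bonds is fast at room temperature), so there is no enantiomer to select and no stereocentre to set.

**Retrosynthetic overview** (numbers follow the forward route)

1. Target 10 has no C–C bond outside its two benzene rings. The strategic bond is the diaryl ether C–O bond between C-2 of the bromophenol ring (ring B) and the phenolic oxygen of the bromoguaiacol ring (ring A).
2. Key disconnection: 10 ⇒ phenol 2 + o-quinone diazide 7. Under Rh(II), C-2 of ring B, the ortho carbon of a phenol and normally a nucleophilic enol α-carbon, reacts with reversed polarity as an electrophilic α-oxo carbenoid (an enolonium-type synthon). It inserts into the O–H bond of 2 and releases the free ortho-OH of 10 directly.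
3. 7 ⇐ aminophenol 5 (diazotisation) ⇐ 4 (O-demethylation) ⇐ o-anisidine 3 (NH2-directed dibromination).
4. 2 ⇐ guaiacol 1 (OH-directed dibromination).
5. No ring is formed. Both benzene rings are bought, each is brominated before the union, and the two halves are joined in the last step.

**Route**

Step 1
Reactants: 1 guaiacol (2-methoxyphenol)
Product: 2 2,4-dibromo-6-methoxyphenol
Conditions: Br2 (2.05 equiv), NaOAc (2.2 equiv), AcOH, 10 °C → rt
Reagents that add atoms: bromine, BrBr
Why: Electrophilic aromatic bromination in which the free OH outranks OMe as director, so bromine enters para and then ortho to OH (C-4 and C-6 of guaiacol) while acetate removes HBr; no stereocentre is formed.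

Step 2
Reactants: 3 o-anisidine (2-methoxyaniline)
Product: 4 2,4-dibromo-6-methoxyaniline
Conditions: NBS (2.05 equiv), MeCN, 0 °C → rt
Reagents that add atoms: N-bromosuccinimide, O=C1CCC(=O)N1Br
Why: Electrophilic aromatic bromination directed by the free NH2 (a stronger donor than OMe) to its para and free ortho positions, which places both bromines ortho/para to the carbon that later carries the ether oxygen; no stereocentre is formed.

Step 3
Reactants: 4 2,4-dibromo-6-methoxyaniline
Product: 5 2-amino-3,5-dibromophenol
Conditions: BBr3 (3 equiv), CH2Cl2, −78 °C → rt; then H2O, NaHCO3 to pH 6–7, under N2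
Reagents that add atoms: none
Why: Lewis-acid cleavage of an aryl methyl ether (BBr3 demethylation, bromide attacks the O-methyl of the boron-complexed ether); the amine binds one equivalent of BBr3 (hence the excess) and the aryl bromides are inert; no stereocentre is formed.

Step 4
Reactants: 5 2-amino-3,5-dibromophenol
Product: 7 3,5-dibromo-6-diazocyclohexa-2,4-dien-1-one, via diazonium hydrogen sulfate 6 (not isolated)
Conditions: NaNO2 (1.05 equiv), aq H2SO4/AcOH, 0 °C; NaOAc to pH 5; extracted into DCE, washed (aq NaHCO3, H2O), dried (MgSO4); kept cold and dark as a solution, never evaporated to dryness, used at once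
Reagents that add atoms: sodium nitrite, [Na+].[O-]N=O
Why: Diazotisation of a primary arylamine, after which the very acidic ortho-OH of diazonium ion 6 is deprotonated on buffering to give the neutral, extractable o-quinone diazide (diazooxide); H2SO4 is used instead of HCl to avoid halide exchange at the N2+-activated C–Br positions; no stereocentre is formed.

Step 5
Reactants: 7 3,5-dibromo-6-diazocyclohexa-2,4-dien-1-one; 2 2,4-dibromo-6-methoxyphenol
Product: 10 3,5-dibromo-2-(2,4-dibromo-6-methoxyphenoxy)phenol, via rhodium carbenoid 8 (not isolated), via oxonium ylide 9 (not isolated)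
Conditions: Rh2(esp)2 (2 mol%), 2 (3 equiv, excess recovered), 4 Å MS, DCE, 60 °C, solution of 7 added over 4 h by syringe pump
Reagents that add atoms: none
Why: Proposed new method: Rh(II) extrudes N2 from 7 to give carbenoid 8, in which the phenol ortho-carbon is a strongly electrophilic α-oxo carbene carbon; the acidic phenol 2, whose ortho and para positions are all blocked so that C–H arylation cannot compete, adds through oxygen to give oxonium ylide 9, and its O-to-O proton shift is driven by re-aromatisation to the 2-aryloxyphenol; the closest known reaction type is Rh(II)-catalysed carbenoid O–H insertion of diazo carbonyl compounds and quinone diazides into alcohols and phenols, untested for this bromine-flanked diazide and this hindered phenol; slow addition and excess 2 suppress carbene dimerisation and a second insertion into the product OH; no stereocentre is formed.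

**Compound list**

1 | guaiacol (2-methoxyphenol) | COc1ccccc1O | starting material
2 | 2,4-dibromo-6-methoxyphenol | COc1cc(Br)cc(Br)c1O | intermediate
3 | o-anisidine (2-methoxyaniline) | COc1ccccc1N | starting material
4 | 2,4-dibromo-6-methoxyaniline | COc1cc(Br)cc(Br)c1N | intermediate
5 | 2-amino-3,5-dibromophenol | Nc1c(O)cc(Br)cc1Br | intermediate
6 | 2,4-dibromo-6-hydroxybenzenediazonium hydrogen sulfate (formed in the flask, not isolated) | Oc1cc(Br)cc(Br)c1[N+]#N.OS(=O)(=O)[O-] | intermediate
7 | 3,5-dibromo-6-diazocyclohexa-2,4-dien-1-one (o-quinone diazide, equivalent to 3,5-dibromo-2-diazoniophenolate) | O=C1C=C(Br)C=C(Br)C1=[N+]=[N-] | intermediate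
8 | rhodium carbenoid: 7 with N2 replaced by the axial Rh of Rh2(esp)2; bridging ligands and second Rh not drawn (formed in the flask, not isolated) | O=C1C=C(Br)C=C(Br)C1=[Rh] | intermediate
9 | oxonium ylide: (2,4-dibromo-6-methoxyphenyl)(2,4-dibromo-6-oxidophenyl)oxonium zwitterion (formed in the flask, not isolated) | COc1cc(Br)cc(Br)c1[OH+]c1c([O-])cc(Br)cc1Br | intermediate
10 | 3,5-dibromo-2-(2,4-dibromo-6-methoxyphenoxy)phenol | COc1cc(Br)cc(Br)c1Oc1c(O)cc(Br)cc1Br | target

**Step count and risk**

Total step count: 5. Longest linear sequence: 4 steps (3 → 4 → 5 → 7 → 10).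

Steps most likely to fail:

Step 5 (carbenoid O–H insertion). The hindered, weakly nucleophilic phenol 2 may not intercept the carbenoid, so that carbene dimer, ring contraction or double insertion prevails. The fallback sets out from 4, uses 2, and comes back at 10. It makes the same ring carbon electrophilic as an aryl-λ3-iodane instead of a carbenoid. Aniline 4 is diazotised in one pot (NaNO2, TsOH·H2O, MeCN/H2O, rt) to 2,4-dibromo-6-methoxybenzenediazonium p-toluenesulfonate F1, which KI converts in the same flask into 1,5-dibromo-2-iodo-3-methoxybenzene F2. Oxidation with mCPBA/TsOH·H2O in MeCN and capture with 1,3,5-trimethoxybenzene gives (2,4-dibromo-6-methoxyphenyl)(2,4,6-trimethoxyphenyl)iodonium p-toluenesulfonate F3. Metal-free O-arylation of phenol 2 (K2CO3, toluene, 60 °C; the electron-rich trimethoxyphenyl group is the ligand that is not transferred) gives the symmetrical bis(2,4-dibromo-6-methoxyphenyl) ether F4. One of its two equivalent methyl ethers is then cleaved with BBr3 (1.0 equiv, CH2Cl2, −78 → 0 °C, stopped at partial conversion, F4 recycled) to give 10.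

Step 4 (diazotisation to the quinone diazide). The free aminophenol may be oxidised or may self-couple to azo compounds, or 7 may be too unstable to handle. The fallback sets out from 2 and comes back at 10. It gives up the diazo compound and brings in ring B with its oxygen masked as a formyl group. Phenol 2 displaces fluoride from purchased 3,5-dibromo-2-fluorobenzaldehyde F5 (K2CO3, DMAc, 120 °C; SNAr activated by the ortho-CHO) to give 3,5-dibromo-2-(2,4-dibromo-6-methoxyphenoxy)benzaldehyde F6. Baeyer–Villiger (Dakin-type) oxidation with mCPBA in CH2Cl2 at reflux gives 3,5-dibromo-2-(2,4-dibromo-6-methoxyphenoxy)phenyl formate F7, and methanolysis (K2CO3, MeOH, rt) gives 10.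

Step 1 (dibromination of guaiacol). The 4,5-dibromo isomer or a tribromide may form and be hard to separate. The fallback sets out from 4 and comes back at 2. The bromine pattern is fixed by the amino group and the nitrogen is then exchanged for oxygen. Aniline 4 is diazotised (NaNO2, aq H2SO4, 0 °C) to 2,4-dibromo-6-methoxybenzenediazonium hydrogen sulfate F8, and hydroxy-dediazoniation at room temperature (Cu2O, Cu(NO3)2, H2O; mild enough to leave the N2+-activated C–Br bonds intact) gives 2.

**Further compounds**

F1 | step 5 | 2,4-dibromo-6-methoxybenzenediazonium p-toluenesulfonate | COc1cc(Br)cc(Br)c1[N+]#N.Cc1ccc(S(=O)(=O)[O-])cc1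
F2 | step 5 | 1,5-dibromo-2-iodo-3-methoxybenzene | COc1cc(Br)cc(Br)c1I
F3 | step 5 | (2,4-dibromo-6-methoxyphenyl)(2,4,6-trimethoxyphenyl)iodonium p-toluenesulfonate | COc1cc(Br)cc(Br)c1[I+]c1c(OC)cc(OC)cc1OC.Cc1ccc(S(=O)(=O)[O-])cc1
F4 | step 5 | bis(2,4-dibromo-6-methoxyphenyl) ether | COc1cc(Br)cc(Br)c1Oc1c(OC)cc(Br)cc1Br
F5 | step 4 | 3,5-dibromo-2-fluorobenzaldehyde (purchased, not made) | O=Cc1cc(Br)cc(Br)c1F
F6 | step 4 | 3,5-dibromo-2-(2,4-dibromo-6-methoxyphenoxy)benzaldehyde | COc1cc(Br)cc(Br)c1Oc1c(C=O)cc(Br)cc1Br
F7 | step 4 | 3,5-dibromo-2-(2,4-dibromo-6-methoxyphenoxy)phenyl formate | COc1cc(Br)cc(Br)c1Oc1c(OC=O)cc(Br)cc1Br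
F8 | step 1 | 2,4-dibromo-6-methoxybenzenediazonium hydrogen sulfate | COc1cc(Br)cc(Br)c1[N+]#N.OS(=O)(=O)[O-]
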